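The route rests on cutting the C1'–C2' bond in each of rings D and E. Both rings carry oxygen at C2', C4' and C6' and are tied through C1' to C3 and C5 of ring C. That is the carbonyl pattern of an ArCH2–CO–CH2–CO–CH2–CO2Me chain, so the crowded biaryl bonds can be installed as plain benzylic bonds. Precursor 10 is ring C (three OMe, C1 benzyl ether) with two such 3,5-dioxohexanoate arms. One Mg(OMe)2 treatment closes both arms by Claisen C-acylation and aromatisation to 12. Rings A and B follow as bromide 21 by copper-catalysed etherification of the unmasked C1 hydroxyl. BBr3 then frees thirteen phenols.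

Key step: step 6

Remark: ring C is numbered from the carbon bearing the ether oxygen to ring B (C1), primed locants start at the ring D or ring E carbon bonded to ring C, and chain locants start at the ester carbon; the target has no stereocentre and no stereogenic axis (rings D and E are symmetric about their biaryl bonds), so nothing stereochemical has to be set; 2,4,6-trimethoxyphenol is assumed to be purchasable.

Step 1
Reactants: 1 2,4,6-trimethoxyphenol
Product: 2 2-(benzyloxy)-1,3,5-trimethoxybenzene
Conditions: BnBr (1.2 equiv), K2CO3 (2 equiv), DMF, 50 °C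
Reagents that add atoms: benzyl bromide, BrCc1ccccc1
Why: Williamson ether synthesis in which the phenoxide of 1 is alkylated on oxygen by a primary benzylic bromide, giving the only ether of the series that hydrogenolysis can later remove.

Step 2
Reactants: 2 2-(benzyloxy)-1,3,5-trimethoxybenzene
Product: 3 1-(benzyloxy)-3,5-dibromo-2,4,6-trimethoxybenzene
Conditions: NBS (2.1 equiv), MeCN, 0 °C to rt, dark
Reagents that add atoms: N-bromosuccinimide, O=C1CCC(=O)N1Br
Why: Electrophilic aromatic bromination, in which C3 and C5 are the only free positions of ring C and each lies ortho or para to three alkoxy groups, so polar conditions in the dark should fill both without touching the benzylic CH2 or the unactivated phenyl ring.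

Step 3
Reactants: 3 1-(benzyloxy)-3,5-dibromo-2,4,6-trimethoxybenzene; 4 ethyl bromoacetate
Product: 6 diethyl 2,2'-[5-(benzyloxy)-2,4,6-trimethoxybenzene-1,3-diyl]diacetate, via Reformatsky reagent 5 (not isolated)
Conditions: Zn dust (TMSCl-activated), 4 (5 equiv), THF, 40 °C; then 3, Pd2(dba)3 (2.5 mol%), XPhos (6 mol%), THF, 65 °C
Reagents that add atoms: none
Why: Negishi-type α-arylation of a Reformatsky reagent, in which the bulky electron-rich XPhos complex of zerovalent palladium inserts into the di-ortho-alkoxy C–Br bonds, the neutral zinc enolate 5 transmetalates without strong base, and crowding speeds the reductive elimination that forms each ArCH2 bond.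

Step 4
Reactants: 6 diethyl 2,2'-[5-(benzyloxy)-2,4,6-trimethoxybenzene-1,3-diyl]diacetate
Product: 7 2,2'-[5-(benzyloxy)-2,4,6-trimethoxybenzene-1,3-diyl]bis(N-methoxy-N-methylacetamide)
Conditions: MeNH(OMe)·HCl (5 equiv), iPrMgCl (10 equiv), THF, −20 to 0 °C; aq NH4Cl
Reagents that add atoms: N,O-dimethylhydroxylamine hydrochloride, CNOC.Cl
Why: Weinreb amide synthesis by ester aminolysis, in which the weakly basic magnesium amide formed in the flask adds to the unhindered ester carbonyls faster than it enolises them and leaves all aryl ethers alone.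

Step 5
Reactants: 7 2,2'-[5-(benzyloxy)-2,4,6-trimethoxybenzene-1,3-diyl]bis(N-methoxy-N-methylacetamide); 8 methyl acetoacetate
Product: 10 dimethyl 6,6'-[5-(benzyloxy)-2,4,6-trimethoxybenzene-1,3-diyl]bis(3,5-dioxohexanoate), via acetoacetate dianion 9 (not isolated)
Conditions: 8 (5 equiv), LiN(iPr)2 (LDA, 10 equiv), THF, −78 to 0 °C; then 7, −78 to 0 °C; cold 1 M HCl
Reagents that add atoms: none
Why: γ-Acylation of a β-keto ester dianion by a Weinreb amide, in which the terminal carbanion of 9 is the more nucleophilic site and the lithium-chelated tetrahedral adduct persists until the acidic quench, so neither over-addition nor proton transfer from an acidic product to unreacted dianion should interfere.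

Step 6
Reactants: 10 dimethyl 6,6'-[5-(benzyloxy)-2,4,6-trimethoxybenzene-1,3-diyl]bis(3,5-dioxohexanoate)
Product: 12 5'-(benzyloxy)-2',4',6'-trimethoxy-[1,1':3',1''-terphenyl]-2,2'',4,4'',6,6''-hexol, via monocyclised diketo ester 11 (not isolated)
Conditions: Mg(OMe)2 (10 equiv), MeOH (0.02 M), reflux, Ar; cold 1 M HCl
Reagents that add atoms: none
Why: Mg(OMe)2 turns each arm into its magnesium chelate, a small equilibrium share of the enolate deprotonated at the benzylic carbon C6 (α to the C5 ketone, the future C1') adds to the magnesium-activated ester carbonyl C1 (the future C2'), methoxide leaves, and the 2-arylcyclohexane-1,3,5-trione enolises at once to the aromatic triol, first in one arm (11) and then in the other. The closest known reactions are the Claisen (Dieckmann-type) cyclisation of polyketo esters to phloroglucinols under Mg(OMe)2 or alkoxide and the alkoxide closure of 6-aryl-5-oxohexanoates to cyclohexane-1,3-diones carrying a 2,6-disubstituted aryl group at C2. Ring D and ring E each close in the 6-(enolendo)-exo-trig mode. No stereocentre is created, and no atropisomers can arise because both new rings are symmetric about the biaryl bond. The selectivity needed is C-acylation over O-acylation by the C5 enolate oxygen (lactone formation): methanolic methoxide re-opens the lactone to the methyl ester, whereas C-acylation is made irreversible by aromatisation, so the equilibria should drain to 12, and the methyl ester matches the base so that transesterification changes nothing. Within one arm no other five- or six-membered aldol or Claisen ring is possible, a bridge between the meta-placed arms would be a strained metacyclophane, and dilution holds back intermolecular condensation.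

Step 7
Reactants: 12 5'-(benzyloxy)-2',4',6'-trimethoxy-[1,1':3',1''-terphenyl]-2,2'',4,4'',6,6''-hexol
Product: 13 5'-(benzyloxy)-2,2',2'',4,4',4'',6,6',6''-nonamethoxy-1,1':3',1''-terphenyl
Conditions: Me2SO4 (12 equiv), K2CO3 (15 equiv), acetone, reflux, Ar
Reagents that add atoms: dimethyl sulfate, COS(=O)(=O)OC
Why: Williamson-type O-methylation, in which the hard electrophile Me2SO4 with the weak base K2CO3 in acetone directs phloroglucinol-type phenoxides to react on oxygen and not on ring carbon, and the excess should carry all six hydroxyls, the four next to the biaryl bonds included, to the ether.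

Step 8
Reactants: 13 5'-(benzyloxy)-2,2',2'',4,4',4'',6,6',6''-nonamethoxy-1,1':3',1''-terphenyl
Product: 14 2,2',2'',4,4',4'',6,6',6''-nonamethoxy-[1,1':3',1''-terphenyl]-5'-ol
Conditions: H2 (1 atm), 10% Pd/C, EtOAc–MeOH, rt
Reagents that add atoms: none
Why: Catalytic hydrogenolysis of a benzyl aryl ether, which cleaves only the benzylic C–O bond and leaves methyl ethers and biaryl bonds untouched, so the C1 hydroxyl of ring C is the single free phenol.

Step 9
Reactants: 15 1-bromo-3,5-dimethoxybenzene
Product: 17 2-bromo-4,6-dimethoxybenzaldehyde, via aryl iminium salt 16 (not isolated)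
Conditions: POCl3 (1.5 equiv), DMF, 0 to 90 °C; ice-water
Reagents that add atoms: N,N-dimethylformamide, CN(C)C=O; water, O
Why: Vilsmeier–Haack formylation, in which the chloroiminium ion attacks C2 (para to one methoxy group and ortho to the other) and, as is usual for resorcinol dimethyl ethers, avoids the position between both methoxy groups, after which water hydrolyses 16.

Step 10
Reactants: 17 2-bromo-4,6-dimethoxybenzaldehyde
Product: 19 2-bromo-4,6-dimethoxyphenol, via aryl formate 18 (not isolated)
Conditions: mCPBA (1.3 equiv), CH2Cl2, 0 °C to rt; aq NaHCO3 wash; K2CO3 (20 mol%), MeOH, rt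
Reagents that add atoms: 3-chloroperoxybenzoic acid, OOC(=O)c1cccc(Cl)c1
Why: Baeyer–Villiger oxidation, in which the aryl group, made electron-rich by an ortho and a para methoxy group, migrates in the Criegee adduct in preference to hydride, and base-catalysed methanolysis of formate 18 frees the phenol.

Step 11
Reactants: 19 2-bromo-4,6-dimethoxyphenol; 20 3,5-dimethoxyphenylboronic acid
Product: 21 1-bromo-2-(3,5-dimethoxyphenoxy)-3,5-dimethoxybenzene
Conditions: Cu(OAc)2 (2 equiv), pyridine (5 equiv), 4 Å MS, CH2Cl2, rt, dry air
Reagents that add atoms: none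
Why: Chan–Lam–Evans coupling, in which the boronic acid transmetalates to a copper phenoxide and C–O reductive elimination takes place at room temperature, conditions that accept 2,6-disubstituted phenols and leave the aryl bromide intact.

Step 12
Reactants: 14 2,2',2'',4,4',4'',6,6',6''-nonamethoxy-[1,1':3',1''-terphenyl]-5'-ol; 21 1-bromo-2-(3,5-dimethoxyphenoxy)-3,5-dimethoxybenzene
Product: 22 5'-[2-(3,5-dimethoxyphenoxy)-3,5-dimethoxyphenoxy]-2,2',2'',4,4',4'',6,6',6''-nonamethoxy-1,1':3',1''-terphenyl
Conditions: CuI (20 mol%), picolinic acid (40 mol%), K3PO4 (3 equiv), DMSO, 110 °C, Ar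
Reagents that add atoms: none
Why: Ligand-accelerated Ullmann diaryl ether synthesis, using a catalyst system suited to ortho-substituted partners, in which the phenoxide of 14 binds monovalent copper, bromide 21 with its single ortho substituent adds oxidatively, and C–O reductive elimination forms the ring B–O–ring C bond.

Step 13
Reactants: 22 5'-[2-(3,5-dimethoxyphenoxy)-3,5-dimethoxyphenoxy]-2,2',2'',4,4',4'',6,6',6''-nonamethoxy-1,1':3',1''-terphenyl
Product: 23 CNP0228669.0, 5'-[2-(3,5-dihydroxyphenoxy)-3,5-dihydroxyphenoxy]-[1,1':3',1''-terphenyl]-2,2',2'',4,4',4'',6,6',6''-nonol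
Conditions: BBr3 (30 equiv), CH2Cl2, −78 °C to rt, Ar; ice-water; Sephadex LH-20
Reagents that add atoms: none
Why: Lewis-acid cleavage of aryl methyl ethers, in which BBr3 binds each methoxy oxygen and bromide removes the methyl group by SN2 attack while the two diaryl ether and two biaryl bonds offer no sp3 carbon and survive, and quenching by water instead of methanol avoids acid-catalysed re-etherification of the phloroglucinol rings.

Compound list
1 | 2,4,6-trimethoxyphenol | COc1cc(OC)c(O)c(OC)c1 | starting material
2 | 2-(benzyloxy)-1,3,5-trimethoxybenzene | COc1cc(OC)c(OCc2ccccc2)c(OC)c1 | intermediate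
3 | 1-(benzyloxy)-3,5-dibromo-2,4,6-trimethoxybenzene | COc1c(Br)c(OC)c(OCc2ccccc2)c(OC)c1Br | intermediate
4 | ethyl bromoacetate | CCOC(=O)CBr | starting material
5 | (2-ethoxy-2-oxoethyl)zinc bromide (Reformatsky reagent) | CCOC(=O)C[Zn]Br | intermediate
6 | diethyl 2,2'-[5-(benzyloxy)-2,4,6-trimethoxybenzene-1,3-diyl]diacetate | CCOC(=O)Cc1c(OC)c(CC(=O)OCC)c(OC)c(OCc2ccccc2)c1OC | intermediate
7 | 2,2'-[5-(benzyloxy)-2,4,6-trimethoxybenzene-1,3-diyl]bis(N-methoxy-N-methylacetamide) | CON(C)C(=O)Cc1c(OC)c(CC(=O)N(C)OC)c(OC)c(OCc2ccccc2)c1OC | intermediate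
8 | methyl acetoacetate | COC(=O)CC(C)=O | starting material
9 | dilithium dianion of methyl acetoacetate | [Li+].[Li+].C=C([O-])C=C([O-])OC | intermediate
10 | dimethyl 6,6'-[5-(benzyloxy)-2,4,6-trimethoxybenzene-1,3-diyl]bis(3,5-dioxohexanoate) | COC(=O)CC(=O)CC(=O)Cc1c(OC)c(CC(=O)CC(=O)CC(=O)OC)c(OC)c(OCc2ccccc2)c1OC | intermediate
11 | methyl 6-[3-(benzyloxy)-2,4,6-trimethoxy-5-(2,4,6-trihydroxyphenyl)phenyl]-3,5-dioxohexanoate | COC(=O)CC(=O)CC(=O)Cc1c(OC)c(-c2c(O)cc(O)cc2O)c(OC)c(OCc2ccccc2)c1OC | intermediate
12 | 5'-(benzyloxy)-2',4',6'-trimethoxy-[1,1':3',1''-terphenyl]-2,2'',4,4'',6,6''-hexol | COc1c(OCc2ccccc2)c(OC)c(-c2c(O)cc(O)cc2O)c(OC)c1-c1c(O)cc(O)cc1O | intermediate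
13 | 5'-(benzyloxy)-2,2',2'',4,4',4'',6,6',6''-nonamethoxy-1,1':3',1''-terphenyl | COc1c(OCc2ccccc2)c(OC)c(-c2c(OC)cc(OC)cc2OC)c(OC)c1-c1c(OC)cc(OC)cc1OC | intermediate
14 | 2,2',2'',4,4',4'',6,6',6''-nonamethoxy-[1,1':3',1''-terphenyl]-5'-ol | COc1c(O)c(OC)c(-c2c(OC)cc(OC)cc2OC)c(OC)c1-c1c(OC)cc(OC)cc1OC | intermediate
15 | 1-bromo-3,5-dimethoxybenzene | COc1cc(Br)cc(OC)c1 | starting material
16 | (2-bromo-4,6-dimethoxybenzylidene)dimethyliminium dichlorophosphate | C[N+](C)=Cc1c(Br)cc(OC)cc1OC.[O-]P(=O)(Cl)Cl | intermediate
17 | 2-bromo-4,6-dimethoxybenzaldehyde | COc1cc(Br)c(C=O)c(OC)c1 | intermediate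
18 | 2-bromo-4,6-dimethoxyphenyl formate | COc1cc(Br)c(OC=O)c(OC)c1 | intermediate
19 | 2-bromo-4,6-dimethoxyphenol | COc1cc(Br)c(O)c(OC)c1 | intermediate
20 | 3,5-dimethoxyphenylboronic acid | COc1cc(OC)cc(B(O)O)c1 | starting material
21 | 1-bromo-2-(3,5-dimethoxyphenoxy)-3,5-dimethoxybenzene | COc1cc(OC)cc(Oc2c(Br)cc(OC)cc2OC)c1 | intermediate
22 | 5'-[2-(3,5-dimethoxyphenoxy)-3,5-dimethoxyphenoxy]-2,2',2'',4,4',4'',6,6',6''-nonamethoxy-1,1':3',1''-terphenyl | COc1cc(OC)cc(Oc2c(OC)cc(OC)cc2Oc2c(OC)c(-c3c(OC)cc(OC)cc3OC)c(OC)c(-c3c(OC)cc(OC)cc3OC)c2OC)c1 | intermediate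
23 | CNP0228669.0 (achiral) | Oc1cc(O)cc(Oc2c(O)cc(O)cc2Oc2c(O)c(-c3c(O)cc(O)cc3O)c(O)c(-c3c(O)cc(O)cc3O)c2O)c1 | target

Total step count: 13. Longest linear sequence: 10 (steps 1–8, 12, 13). The ring AB branch (steps 9–11) joins at step 12.

Steps most likely to fail

Step 6. The closure may be outrun by O-acylation of the C5 enolate onto the ester or by methoxide-induced retro-Claisen scission of the arms, or it may stop after the first ring. The fallback sets out from 3 and comes back at 13. Ring construction is given up and preformed rings are attached instead. 1,3,5-Trimethoxybenzene is lithiated (nBuLi, THF, 0 °C) to 2,4,6-trimethoxyphenyllithium F1. This is transmetalated with ZnCl2 to (2,4,6-trimethoxyphenyl)zinc chloride F2. F2 is coupled twice with 3 under Negishi conditions developed for tetra-ortho-substituted biaryls (Pd2(dba)3, RuPhos, THF–NMP, 100 °C), which should give 13 directly.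

Step 12. The crowded phenoxide may bind copper poorly and the electron-rich bromide may add slowly, so that reduction of the bromide and oxidative loss of the phenol outrun C–O bond formation. The fallback sets out from 21 and comes back at 22. The polarity of ring B is inverted. Bromine–lithium exchange (nBuLi, THF, −78 °C) gives [2-(3,5-dimethoxyphenoxy)-3,5-dimethoxyphenyl]lithium F3. B(OiPr)3 followed by aqueous HCl gives [2-(3,5-dimethoxyphenoxy)-3,5-dimethoxyphenyl]boronic acid F4. Oxidative Chan–Lam–Evans coupling of F4 with phenol 14 (Cu(OAc)2, pyridine, 4 Å MS, CH2Cl2, air, rt) should then form 22 at room temperature.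

Step 3. Oxidative addition at the doubly flanked C–Br bonds may be slow, so that the reaction stalls after one arylation or loses bromine by protodehalogenation. The fallback sets out from 2 and comes back at 6, and it uses no cross-coupling. The still free, strongly nucleophilic C3 and C5 positions of 2 undergo twofold Friedel–Crafts hydroxyalkylation with ethyl glyoxylate (SnCl4, CH2Cl2, −40 °C). This gives diethyl 2,2'-[5-(benzyloxy)-2,4,6-trimethoxybenzene-1,3-diyl]bis(2-hydroxyacetate) F5, a diastereomer mixture of no consequence. Ionic hydrogenation of both electron-rich benzylic alcohols (Et3SiH, CF3CO2H, CH2Cl2, 0 °C) erases the two centres and should give 6.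

Further compounds
F1 | step 6 | 2,4,6-trimethoxyphenyllithium | COc1cc(OC)c([Li])c(OC)c1
F2 | step 6 | (2,4,6-trimethoxyphenyl)zinc chloride | COc1cc(OC)c([Zn]Cl)c(OC)c1
F3 | step 12 | [2-(3,5-dimethoxyphenoxy)-3,5-dimethoxyphenyl]lithium | COc1cc(OC)cc(Oc2c([Li])cc(OC)cc2OC)c1
F4 | step 12 | [2-(3,5-dimethoxyphenoxy)-3,5-dimethoxyphenyl]boronic acid | COc1cc(OC)cc(Oc2c(B(O)O)cc(OC)cc2OC)c1
F5 | step 3 | diethyl 2,2'-[5-(benzyloxy)-2,4,6-trimethoxybenzene-1,3-diyl]bis(2-hydroxyacetate), diastereomer mixture | CCOC(=O)C(O)c1c(OC)c(C(O)C(=O)OCC)c(OC)c(OCc2ccccc2)c1OC
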